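**Retrosynthetic overview**

1. Side chain: the 2Z acetoxymethyl-enoic acid arises by syn conjugate addition of a C12 alkylborane (hydroboration of a C9 vinyl group) to tert-butyl 4-acetoxybut-2-ynoate, then ester cleavage.
2. The C8 hydroxymethyl group and the C7=C8 alkene arise from a Shapiro reaction of a C8 ketone with a formaldehyde quench.
3. Key step, ring B: one-carbon ring expansion (semipinacol 1,2-shift of the angular quaternary carbon) of a spiro vinyl epoxide made from a trans-hydrindan-1-one; it inserts C9 with its vinyl handle and moves the carbonyl to C8.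
4. Ring A: ring-closing metathesis and hydrogenation of a trans-2-allyl-2-methyl-3-(1,1-dimethylallyl)cyclopentanone.
5. That ketone: enantioselective conjugate reverse-prenylation of 2-methylcyclopent-2-enone with enolate allylation. Ring order: cyclopentanone (purchased), then ring A, then ring B (five to six).

Assumption: C-numbers in the overview are labdane numbers (C17 is the hydroxymethyl carbon); locants in the steps are those of the compound names.

**Route**

Step 1
Reactants: 1 1-chloro-3-methylbut-2-ene
Product: 3 trimethyl(3-methylbut-2-en-1-yl)silane, via prenylmagnesium chloride 2 (not isolated)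
Conditions: Mg, Me3SiCl, THF, 0 °C to rt
Reagents that add atoms: chlorotrimethylsilane C[Si](C)(C)Cl
Why: Barbier-type silylation of an allylic Grignard reagent, which is silylated at its unhindered primary terminus (the standard prenylsilane preparation).

Step 2
Reactants: 4 2-methylcyclopent-2-en-1-one; 3 trimethyl(3-methylbut-2-en-1-yl)silane; 5 3-bromoprop-1-ene
Product: 8 (2R,3R)-2-methyl-3-(2-methylbut-3-en-2-yl)-2-(prop-2-en-1-yl)cyclopentan-1-one, via silyl enol ether 6 (not isolated), via lithium enolate 7 (not isolated)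
Conditions: chiral imidodiphosphorimidate (IDPi) Brønsted acid (2 mol%, enantiomer giving 3R), toluene, −60 °C; then MeLi, THF, 0 °C; then 5, DMPU, −78 to 0 °C
Reagents that add atoms: none
Why: Proposed new method: an enantioselective Hosomi–Sakurai conjugate reverse-prenylation under silylium counteranion-directed catalysis, in which the confined IDPi acid is silylated by 3, the silylium ion pair O-silylates enone 4, the prenylsilane attacks C3 of the ion-paired siloxyallyl cation through its γ-carbon (SE2') on the face left open by the chiral anion (sets C3 as R) and silyl transfer releases enol silane 6 with a fixed double-bond position, after which MeLi unmasks enolate 7 and allyl bromide alkylates it anti to the bulky tertiary group (sets the quaternary C2 as R); the closest known reaction types are the TiCl4-mediated Sakurai reverse-prenylation of enones and IDPi-catalysed Mukaiyama–Michael and aldehyde allylation reactions.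

Step 3
Reactants: 8 (2R,3R)-2-methyl-3-(2-methylbut-3-en-2-yl)-2-(prop-2-en-1-yl)cyclopentan-1-one
Product: 10 (3aR,7aR)-4,4,7a-trimethyloctahydro-1H-inden-1-one, via hexahydroindenone 9 (not isolated)
Conditions: second-generation Grubbs catalyst (3 mol%), CH2Cl2, 40 °C; then Pd/C, H2 (1 atm), EtOAc, rt
Reagents that add atoms: none
Why: Ring-closing olefin metathesis between the allyl and the neopentyl vinyl group closes ring A as a trans-fused cyclohexene without touching the two stereocentres, and hydrogenation over Pd/C saturates the disubstituted alkene while leaving the ketone.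

Step 4
Reactants: 10 (3aR,7aR)-4,4,7a-trimethyloctahydro-1H-inden-1-one; 11 3-chloroprop-1-ene
Product: 14 (1R,3aR,7aR)-3'-ethenyl-4,4,7a-trimethyloctahydrospiro[indene-1,2'-oxirane] (both C3' epimers), via chloroallyllithium 12 (not isolated), via lithium chlorohydrin alkoxide 13 (not isolated)
Conditions: 11, LiN(iPr)2, THF, −90 °C; then 10, −90 °C to rt
Reagents that add atoms: none
Why: Carbenoid addition with Darzens-type closure, in which α-chloroallyllithium adds through its chlorine-bearing carbon to the ketone from the face opposite the angular methyl group (spiro carbon R) and the alkoxide displaces chloride on warming; the epoxide CH centre is uncontrolled and is erased in step 5.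

Step 5
Reactants: 14 (1R,3aR,7aR)-3'-ethenyl-4,4,7a-trimethyloctahydrospiro[indene-1,2'-oxirane]
Product: 15 (1S,4aR,8aR)-1-ethenyl-5,5,8a-trimethyloctahydronaphthalen-2(1H)-one
Conditions: Pd2(dba)3·CHCl3 (2.5 mol%), P(OPh)3 (10 mol%), toluene, 60 °C
Reagents that add atoms: none
Why: Proposed new method: a zerovalent-palladium-catalysed semipinacol (Wagner–Meerwein) ring expansion of an unstrained spiro vinyl epoxide, in which ionisation gives a zwitterionic π-allylpalladium alkoxide that has no hydrogen on the carbinol carbon for β-hydride elimination and so can only re-close or let the electron-rich quaternary ring carbon migrate (with retention) to the allyl terminus anti to palladium, forming the C=O bond and relieving trans-hydrindane strain, while π–σ–π equilibration makes both epoxide epimers converge and the transition state with the vinyl group pseudo-equatorial (syn to the forming carbonyl oxygen) sets C1 as S; the closest known reaction types are the palladium-catalysed Wagner–Meerwein ring expansion of allylic-carbonate-bearing cyclopropanols and cyclobutanols and the Tsuji–Trost ionisation of vinyl epoxides.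

Step 6
Reactants: 15 (1S,4aR,8aR)-1-ethenyl-5,5,8a-trimethyloctahydronaphthalen-2(1H)-one
Product: 16 N'-[(1S,2E,4aR,8aR)-1-ethenyl-5,5,8a-trimethyloctahydronaphthalen-2(1H)-ylidene]-2,4,6-tri(propan-2-yl)benzenesulfonohydrazide
Conditions: 2,4,6-triisopropylbenzenesulfonohydrazide, pyridinium p-toluenesulfonate (5 mol%), THF, rt
Reagents that add atoms: 2,4,6-tri(propan-2-yl)benzenesulfonohydrazide CC(C)c1cc(C(C)C)c(S(=O)(=O)NN)c(C(C)C)c1
Why: Hydrazone condensation under near-neutral conditions that do not epimerise or conjugate the α-vinyl ketone; the N–N bond settles anti to the more substituted α-carbon (E), which fixes the regiochemistry of step 7.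

Step 7
Reactants: 16 N'-[(1S,2E,4aR,8aR)-1-ethenyl-5,5,8a-trimethyloctahydronaphthalen-2(1H)-ylidene]-2,4,6-tri(propan-2-yl)benzenesulfonohydrazide
Product: 19 [(1S,4aR,8aR)-1-ethenyl-5,5,8a-trimethyl-1,4,4a,5,6,7,8,8a-octahydronaphthalen-2-yl]methanol, via hydrazone dianion 17 (not isolated), via vinyllithium 18 (not isolated)
Conditions: n-BuLi (2.2 equiv), THF, −78 to 0 °C; then (CH2O)n, −78 °C to rt; H2O
Reagents that add atoms: formaldehyde C=O
Why: Shapiro reaction, in which the second equivalent of n-BuLi removes the ring CH2 hydrogen syn to the N-sulfonyl group, loss of sulfinate and N2 gives the less substituted vinyllithium, and formaldehyde traps it to give the allylic alcohol with the 2,3-double bond; the C1 centre is not touched.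

Step 8
Reactants: 20 prop-2-yn-1-ol
Product: 23 tert-butyl 4-(acetyloxy)but-2-ynoate, via dilithio propargyl alcohol 21 (not isolated), via lithium alkoxide 22 (not isolated)
Conditions: n-BuLi (2.05 equiv), THF, −78 °C; Boc2O (1.0 equiv), −78 °C; then Ac2O (2.2 equiv), −78 °C to rt
Reagents that add atoms: di-tert-butyl dicarbonate CC(C)(C)OC(=O)OC(=O)OC(C)(C)C; acetic anhydride CC(=O)OC(C)=O
Why: Dianion chemistry (alkoxycarbonylation of a lithium acetylide, then O-acetylation), in which the more basic acetylide carbon is acylated by Boc2O before the alkoxide, which is then acetylated in the same flask.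

Step 9
Reactants: 19 [(1S,4aR,8aR)-1-ethenyl-5,5,8a-trimethyl-1,4,4a,5,6,7,8,8a-octahydronaphthalen-2-yl]methanol; 23 tert-butyl 4-(acetyloxy)but-2-ynoate
Product: 25 tert-butyl (2Z)-3-[(acetyloxy)methyl]-5-[(1S,4aR,8aR)-2-(hydroxymethyl)-5,5,8a-trimethyl-1,4,4a,5,6,7,8,8a-octahydronaphthalen-1-yl]pent-2-enoate, via bis-borane 24 (not isolated)
Conditions: 9-BBN-H dimer (1.1 equiv), THF, 0 °C to rt; then 23, CuOAc (10 mol%), P(OPh)3 (20 mol%), t-BuOK (20 mol%), t-BuOH, 1,4-dioxane, 40 °C; aq work-up
Reagents that add atoms: none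
Why: 9-BBN hydroborates only the monosubstituted vinyl group (anti-Markovnikov; the hydroxyl is carried as its borinate), and copper-catalysed conjugate addition of the alkylborane to the ynoate is a syn-carbocupration followed by protonation with retention, so the new alkyl group ends trans to the ester and the acetoxymethyl group cis to it (2Z).

Step 10
Reactants: 25 tert-butyl (2Z)-3-[(acetyloxy)methyl]-5-[(1S,4aR,8aR)-2-(hydroxymethyl)-5,5,8a-trimethyl-1,4,4a,5,6,7,8,8a-octahydronaphthalen-1-yl]pent-2-enoate
Product: 27 (2Z)-3-[(acetyloxy)methyl]-5-[(1S,4aR,8aR)-2-(hydroxymethyl)-5,5,8a-trimethyl-1,4,4a,5,6,7,8,8a-octahydronaphthalen-1-yl]pent-2-enoic acid, via bis-silyl derivative 26 (not isolated)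
Conditions: Me3SiOTf, 2,6-lutidine, CH2Cl2, 0 °C; then H2O (pH 5 buffer)
Reagents that add atoms: none
Why: Silyl triflate-mediated tert-butyl ester cleavage, which converts the ester to the silyl ester with loss of isobutene under buffered, non-protic conditions that spare the allylic acetate, the Z-enoate and the (transiently silylated) allylic alcohol; aqueous work-up frees the acid and the alcohol.

**Compound list**

1 | 1-chloro-3-methylbut-2-ene | CC(C)=CCCl | starting material
2 | (3-methylbut-2-en-1-yl)magnesium chloride | CC(C)=CC[Mg]Cl | intermediate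
3 | trimethyl(3-methylbut-2-en-1-yl)silane | CC(C)=CC[Si](C)(C)C | intermediate
4 | 2-methylcyclopent-2-en-1-one | CC1=CCCC1=O | starting material
5 | 3-bromoprop-1-ene | C=CCBr | starting material
6 | trimethyl{[(3R)-2-methyl-3-(2-methylbut-3-en-2-yl)cyclopent-1-en-1-yl]oxy}silane | CC1=C(O[Si](C)(C)C)CC[C@@H]1C(C)(C)C=C | intermediate
7 | lithium (3R)-2-methyl-3-(2-methylbut-3-en-2-yl)cyclopent-1-en-1-olate | CC1=C(O[Li])CC[C@@H]1C(C)(C)C=C | intermediate
8 | (2R,3R)-2-methyl-3-(2-methylbut-3-en-2-yl)-2-(prop-2-en-1-yl)cyclopentan-1-one | O=C1CC[C@H](C(C)(C)C=C)[C@@]1(C)CC=C | intermediate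
9 | (3aR,7aR)-4,4,7a-trimethyl-2,3,3a,4,7,7a-hexahydro-1H-inden-1-one | O=C1CC[C@@H]2C(C)(C)C=CC[C@@]12C | intermediate
10 | (3aR,7aR)-4,4,7a-trimethyloctahydro-1H-inden-1-one | O=C1CC[C@@H]2C(C)(C)CCC[C@@]12C | intermediate
11 | 3-chloroprop-1-ene | C=CCCl | starting material
12 | (1-chloroprop-2-en-1-yl)lithium | [Li]C(Cl)C=C | intermediate
13 | lithium (1R,3aR,7aR)-1-(1-chloroprop-2-en-1-yl)-4,4,7a-trimethyloctahydro-1H-inden-1-olate (both side-chain epimers) | [Li]O[C@]1(C(Cl)C=C)CC[C@@H]2C(C)(C)CCC[C@@]12C | intermediate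
14 | (1R,3aR,7aR)-3'-ethenyl-4,4,7a-trimethyloctahydrospiro[indene-1,2'-oxirane] (both C3' epimers) | C=CC1O[C@@]12CC[C@@H]3C(C)(C)CCC[C@@]23C | intermediate
15 | (1S,4aR,8aR)-1-ethenyl-5,5,8a-trimethyloctahydronaphthalen-2(1H)-one | C=C[C@@H]1C(=O)CC[C@@H]2C(C)(C)CCC[C@@]12C | intermediate
16 | N'-[(1S,2E,4aR,8aR)-1-ethenyl-5,5,8a-trimethyloctahydronaphthalen-2(1H)-ylidene]-2,4,6-tri(propan-2-yl)benzenesulfonohydrazide | C=C[C@@H]1/C(=N/NS(=O)(=O)c3c(C(C)C)cc(C(C)C)cc3C(C)C)CC[C@@H]2C(C)(C)CCC[C@@]12C | intermediate
17 | N,C3-dilithio derivative of 16 (hydrazone nitrogen and ring CH2 next to C=N lithiated; stereocentres as in 16) | C=C[C@@H]1/C(=N/N([Li])S(=O)(=O)c3c(C(C)C)cc(C(C)C)cc3C(C)C)C([Li])C[C@@H]2C(C)(C)CCC[C@@]12C | intermediate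
18 | [1-ethenyl-5,5,8a-trimethyl-1,4,4a,5,6,7,8,8a-octahydronaphthalen-2-yl]lithium (stereocentres as in 19) | C=C[C@@H]1C([Li])=CC[C@@H]2C(C)(C)CCC[C@@]12C | intermediate
19 | [(1S,4aR,8aR)-1-ethenyl-5,5,8a-trimethyl-1,4,4a,5,6,7,8,8a-octahydronaphthalen-2-yl]methanol | C=C[C@@H]1C(CO)=CC[C@@H]2C(C)(C)CCC[C@@]12C | intermediate
20 | prop-2-yn-1-ol | C#CCO | starting material
21 | lithium 3-lithioprop-2-yn-1-olate | [Li]C#CCO[Li] | intermediate
22 | lithium 4-tert-butoxy-4-oxobut-2-yn-1-olate | [Li]OCC#CC(=O)OC(C)(C)C | intermediate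
23 | tert-butyl 4-(acetyloxy)but-2-ynoate | CC(=O)OCC#CC(=O)OC(C)(C)C | intermediate
24 | B-alkyl-9-borabicyclo[3.3.1]nonane from 19 (boron on the terminal carbon of the former vinyl group; hydroxyl as its 9-borabicyclononyl borinate; stereocentres as in 19) | B1(C2CCCC1CCC2)CC[C@@H]3C(COB4C5CCCC4CCC5)=CC[C@@H]6C(C)(C)CCC[C@@]36C | intermediate
25 | tert-butyl (2Z)-3-[(acetyloxy)methyl]-5-[(1S,4aR,8aR)-2-(hydroxymethyl)-5,5,8a-trimethyl-1,4,4a,5,6,7,8,8a-octahydronaphthalen-1-yl]pent-2-enoate | CC(=O)OC/C(=C\C(=O)OC(C)(C)C)CC[C@@H]1C(CO)=CC[C@@H]2C(C)(C)CCC[C@@]12C | intermediate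
26 | trimethylsilyl (2Z)-3-[(acetyloxy)methyl]-5-[(1S,4aR,8aR)-5,5,8a-trimethyl-2-{[(trimethylsilyl)oxy]methyl}-1,4,4a,5,6,7,8,8a-octahydronaphthalen-1-yl]pent-2-enoate | CC(=O)OC/C(=C\C(=O)O[Si](C)(C)C)CC[C@@H]1C(CO[Si](C)(C)C)=CC[C@@H]2C(C)(C)CCC[C@@]12C | intermediate
27 | (2Z)-3-[(acetyloxy)methyl]-5-[(1S,4aR,8aR)-2-(hydroxymethyl)-5,5,8a-trimethyl-1,4,4a,5,6,7,8,8a-octahydronaphthalen-1-yl]pent-2-enoic acid | CC(=O)OC/C(=C\C(=O)O)CC[C@@H]1C(CO)=CC[C@@H]2C(C)(C)CCC[C@@]12C | target

**Step count and risks**

Total step count: 10. Longest linear sequence: 9 steps (steps 1 to 7, then 9 and 10; step 8 is the side branch).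

The three steps most likely to fail are steps 2, 5 and 4.

Step 2 (proposed new step). The enantioselective silylium-catalysed reverse-prenylation has not been shown on an α-substituted cyclopentenone with a γ-attacking, hindered allylsilane, so rate and enantioselectivity are uncertain.

Step 5 (proposed new step). Without ring strain the π-allylpalladium alkoxide may simply re-close, may give a 2,5-dihydrofuran by O-attack at the far allyl terminus, or the ring CH2 may migrate instead of the quaternary carbon. The fallback is the known β-oxido carbenoid ring enlargement; it sets out from 10 and rejoins at 15. LiCHBr2 (CH2Br2, lithium 2,2,6,6-tetramethylpiperidide, THF, −78 °C) adds to 10 to give (1R,3aR,7aR)-1-(dibromomethyl)-4,4,7a-trimethyloctahydro-1H-inden-1-ol F1. n-BuLi (3 equiv, −78 °C) effects bromine–lithium exchange and 1,2-shift of the more substituted ring carbon to give the ring-expanded lithium enolate F2. Aldol addition to (phenylselanyl)acetaldehyde gives the β-hydroxy selenide F3, and MeSO2Cl/Et3N removes PhSe and OH to install the vinyl group, giving mainly the C1 epimer of 15, (1R,4aR,8aR)-1-ethenyl-5,5,8a-trimethyloctahydronaphthalen-2(1H)-one F4. Deprotonation (LiN(iPr)2, −78 °C) and kinetic protonation of the dienolate with AcOH from the face opposite the angular methyl group give 15.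

Step 4. α-Chloroallyllithium is short-lived, the ketone is hindered and enolisable, and attack through the CH2 terminus would give a homoallylic alcohol instead of the epoxide. The fallback sets out from 10 and rejoins at 14: a Corey–Chaykovsky-type epoxidation with diphenylsulfonium allylide (allyldiphenylsulfonium tetrafluoroborate, t-BuLi, THF, −78 °C). The less basic ylide adds to the ketone to give the sulfonium betaine F5, which closes to 14 with loss of Ph2S.

Further compounds

F1 | step 5 | (1R,3aR,7aR)-1-(dibromomethyl)-4,4,7a-trimethyloctahydro-1H-inden-1-ol | O[C@]1(C(Br)Br)CC[C@@H]2C(C)(C)CCC[C@@]12C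
F2 | step 5 | lithium (4aR,8aR)-5,5,8a-trimethyl-3,4,4a,5,6,7,8,8a-octahydronaphthalen-2-olate | C1=C(O[Li])CC[C@@H]2C(C)(C)CCC[C@@]12C
F3 | step 5 | (4aR,8aR)-1-[1-hydroxy-2-(phenylselanyl)ethyl]-5,5,8a-trimethyloctahydronaphthalen-2(1H)-one (epimers at C1 and the carbinol carbon) | OC(C[Se]c1ccccc1)C1C(=O)CC[C@@H]2C(C)(C)CCC[C@@]12C
F4 | step 5 | (1R,4aR,8aR)-1-ethenyl-5,5,8a-trimethyloctahydronaphthalen-2(1H)-one | C=C[C@H]1C(=O)CC[C@@H]2C(C)(C)CCC[C@@]12C
F5 | step 4 | (1R,3aR,7aR)-1-[1-(diphenylsulfaniumyl)prop-2-en-1-yl]-4,4,7a-trimethyloctahydro-1H-inden-1-olate (both side-chain epimers) | [O-][C@]1(C(C=C)[S+](c2ccccc2)c2ccccc2)CC[C@@H]2C(C)(C)CCC[C@@]12C
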